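**Retrosynthetic overview**
- The strategy rests on the cyclohexene ring. Its quaternary C1 (CH3 plus the (E)-CH=CH–coumarin-3-yl arm), the adjacent C2–H carrying the second coumarin-3-yl group, and the C3H=C4(CH3)–C5H2–C6H2 remainder form the ortho/para [4+2] pattern of a 1-(coumarin-3-yl)-3-methylbuta-1,3-diene (C2 to C5) with a CH2=C(CH3)–X dienophile (C6, C1).
- X is chosen as CHO (methacrolein), which a chiral boron Lewis acid can bind. The formyl carbon later becomes the alkene carbon on C1.
- Disconnections: coumarin C3–alkene bond (Suzuki–Miyaura with a 3-bromocoumarin); the arm C=C (boryl Takai olefination of the aldehyde); ring bonds C1–C2 and C5–C6 (catalytic enantioselective Diels–Alder); the diene from the same 3-bromocoumarin (Heck coupling, dehydration).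
- Ring order: pyranone first (Knoevenagel condensation and lactonisation on 2,4-dihydroxy-3-methoxybenzaldehyde), cyclohexene second (Diels–Alder), second preformed coumarin attached last.

Key step: step 7

Assumption: the catalyst enantiomer is assigned from the formyl C–H···O pre-transition-state model, which predicts that the catalyst from (S)-α,α-diphenylprolinol exposes the Re face of the α-carbon of s-trans methacrolein and so gives the (1S,2R) aldehyde; should the sense prove opposite, the catalyst from the (R)-prolinol would be used with no other change.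

Step 1
Reactants: 1 2-methoxyresorcinol
Product: 3 2,4-dihydroxy-3-methoxybenzaldehyde, via aryl iminium chloride 2 (not isolated)
Conditions: POCl3 (1.2 equiv), DMF (1.5 equiv), MeCN, −15 °C → rt; then H2O, 50 °C
Reagents that add atoms: N,N-dimethylformamide CN(C)C=O (formyl carbon); water O (carbonyl oxygen)
Why: Vilsmeier–Haack formylation, in which the chloroiminium ion attacks C4 (equivalent to C6 by symmetry), the only position ortho to one hydroxyl and para to the other, and hydrolysis of the iminium salt should give the aldehyde.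

Step 2
Reactants: 3 2,4-dihydroxy-3-methoxybenzaldehyde; 4 Meldrum's acid
Product: 6 7-hydroxy-8-methoxycoumarin-3-carboxylic acid, via arylidene Meldrum's acid 5 (not isolated)
Conditions: piperidinium acetate (10 mol%), EtOH, rt → 70 °C
Reagents that add atoms: none
Why: Knoevenagel condensation followed by attack of the ortho hydroxyl on the dioxanedione carbonyl, which closes the pyranone ring by lactonisation with loss of acetone and leaves the carboxylic acid at C3.

Step 3
Reactants: 6 7-hydroxy-8-methoxycoumarin-3-carboxylic acid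
Product: 8 8-methoxy-7-(triisopropylsilyloxy)coumarin-3-carboxylic acid, via silyl ester silyl ether 7 (not isolated)
Conditions: TIPSCl (2.4 equiv), imidazole (5 equiv), DMF, rt; then THF/AcOH/H2O (3:1:1), rt
Reagents that add atoms: triisopropylsilyl chloride CC(C)[Si](Cl)(C(C)C)C(C)C
Why: Silyl ether formation on the phenol; the carboxyl group is silylated as well, but the silyl ester of this strongly acidic carboxylic acid should be solvolysed by aqueous acetic acid far faster than the hindered aryl triisopropylsilyl ether.

Step 4
Reactants: 8 8-methoxy-7-(triisopropylsilyloxy)coumarin-3-carboxylic acid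
Product: 9 3-bromo-8-methoxy-7-(triisopropylsilyloxy)coumarin
Conditions: NBS (1.1 equiv), LiOAc (0.2 equiv), MeCN/H2O (20:1), rt, dark
Reagents that add atoms: N-bromosuccinimide O=C1CCC(=O)N1Br
Why: Catalytic Hunsdiecker-type bromodecarboxylation of an aryl-conjugated acrylic acid, in which the lithium carboxylate takes up electrophilic bromine at C3, the developing positive charge at C4 is stabilised by the 7-silyloxy group through C4a, and loss of CO2 restores the C3=C4 bond.

Step 5
Reactants: 9 3-bromo-8-methoxy-7-(triisopropylsilyloxy)coumarin; 10 2-methylbut-3-en-2-ol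
Product: 11 3-[(E)-3-hydroxy-3-methylbut-1-enyl]-8-methoxy-7-(triisopropylsilyloxy)coumarin
Conditions: Pd(OAc)2 (5 mol%), P(o-tol)3 (12 mol%), Et3N (3 equiv), DMF, 90 °C
Reagents that add atoms: none
Why: Mizoroki–Heck reaction, in which zerovalent palladium inserts into the C3–Br bond, syn carbopalladation occurs at the unsubstituted alkene terminus, and syn β-hydride elimination (possible only toward the coumarin side) should give the (E)-allylic alcohol.

Step 6
Reactants: 11 3-[(E)-3-hydroxy-3-methylbut-1-enyl]-8-methoxy-7-(triisopropylsilyloxy)coumarin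
Product: 13 3-[(E)-3-methylbuta-1,3-dienyl]-8-methoxy-7-(triisopropylsilyloxy)coumarin, via tertiary allylic mesylate 12 (not isolated)
Conditions: MsCl (2 equiv), Et3N (5 equiv), CH2Cl2, 0 °C → rt
Reagents that add atoms: none
Why: Dehydration through the mesylate, whose ionisation to a conjugated allyl cation and loss of a methyl proton (E1 elimination) can give only the 3-methylbuta-1,3-diene, with the (E)-alkene untouched.

Step 7
Reactants: 13 3-[(E)-3-methylbuta-1,3-dienyl]-8-methoxy-7-(triisopropylsilyloxy)coumarin; 14 methacrolein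
Product: 15 (1S,2R)-1,4-dimethyl-2-[8-methoxy-2-oxo-7-(triisopropylsilyloxy)-2H-chromen-3-yl]cyclohex-3-ene-1-carbaldehyde
Conditions: (3aS)-1-(2-methylphenyl)-3,3-diphenyltetrahydro-1H,3H-pyrrolo[1,2-c][1,3,2]oxazaborole (20 mol%) N-protonated by Tf2NH (20 mol%), 14 (5 equiv), CH2Cl2, −78 → −40 °C
Reagents that add atoms: none
Why: The N-protonated oxazaborolidine binds s-trans methacrolein at boron through the carbonyl lone pair syn to the formyl hydrogen, with a formyl C–H···O contact to the ring oxygen, and the diene adds in a concerted, asynchronous, suprafacial [4+2] cycloaddition; the closest known reaction type is the oxazaborolidinium triflimide catalysed Diels–Alder reaction of 2-methylacrolein with acyclic 1-substituted butadienes. The cyclohexene ring is closed intermolecularly in one event by two C–C bonds, from the diene carbon bearing the coumarin to the enal α-carbon and from the diene CH2 terminus to the enal CH2. The quaternary centre is set by the catalyst: the phenyl group beside the bound enal covers one face, so the diene should reach the Re face of the α-carbon and give the (1S) configuration. The methine centre is set relative to it by the endo orientation of the formyl group over the (E)-diene, which places formyl and coumarinyl cis and the methyl trans to the coumarinyl, hence (2R). The step needs enantioface, endo and ortho/para selectivity: the first comes from the catalyst, the second from secondary overlap of the bound formyl group with the open-chain diene, and the third from the largest HOMO coefficient at the CH2 terminus of the 1-aryl-3-methyl diene matching the large LUMO coefficient at the enal β-carbon. The 7-silyloxy group makes the coumarin a net donor substituent on the diene, and the excess of enal should keep the catalyst from resting on the lactone carbonyl.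

Step 8
Reactants: 15 (1S,2R)-1,4-dimethyl-2-[8-methoxy-2-oxo-7-(triisopropylsilyloxy)-2H-chromen-3-yl]cyclohex-3-ene-1-carbaldehyde; 16 2-(dichloromethyl)-4,4,5,5-tetramethyl-1,3,2-dioxaborolane
Product: 18 pinacol (E)-2-[(1R,2R)-1,4-dimethyl-2-(8-methoxy-2-oxo-7-triisopropylsilyloxy-2H-chromen-3-yl)cyclohex-3-en-1-yl]ethenylboronate, via gem-dichromium boronate 17 (not isolated)
Conditions: CrCl2 (8 equiv), LiI (4 equiv), THF, 25 °C
Reagents that add atoms: none
Why: Boryl Takai–Utimoto olefination, in which divalent chromium turns the dihalomethylboronate into a gem-dichromium reagent that adds to the aldehyde and eliminates to the (E)-alkenylboronate; organochromium reagents are aldehyde-selective, so the lactone should survive, and the quaternary centre has no α-hydrogen to epimerise.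

Step 9
Reactants: 18 pinacol (E)-2-[(1R,2R)-1,4-dimethyl-2-(8-methoxy-2-oxo-7-triisopropylsilyloxy-2H-chromen-3-yl)cyclohex-3-en-1-yl]ethenylboronate; 9 3-bromo-8-methoxy-7-(triisopropylsilyloxy)coumarin
Product: 19 bis(triisopropylsilyl) ether of the target with (1R,2R) ring centres and (E)-alkene
Conditions: [1,1'-bis(diphenylphosphino)ferrocene]palladium dichloride Pd(dppf)Cl2 (5 mol%), K3PO4 (3 equiv), THF/H2O (10:1), 50 °C
Reagents that add atoms: none
Why: Suzuki–Miyaura coupling, in which oxidative addition into the C3–Br bond, transmetalation of the alkenylboronate with retention and reductive elimination should join the second coumarin without changing the (E)-geometry or either stereocentre.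

Step 10
Reactants: 19 bis(triisopropylsilyl) ether of the target
Product: 20 target CNP0264408.1
Conditions: TBAF (2.4 equiv), AcOH (2.6 equiv), THF, 0 °C
Reagents that add atoms: none
Why: Fluoride desilylation of both aryl silyl ethers, with acetic acid buffering the phenoxides and the fluoride so that the two lactones should not be opened.

**Compound list**
1 | 2-methoxyresorcinol (2-methoxybenzene-1,3-diol) | COc1c(O)cccc1O | starting material
2 | N-[(2,4-dihydroxy-3-methoxyphenyl)methylidene]-N-methylmethanaminium chloride | COc1c(O)ccc(C=[N+](C)C)c1O.[Cl-] | intermediate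
3 | 2,4-dihydroxy-3-methoxybenzaldehyde | COc1c(O)ccc(C=O)c1O | intermediate
4 | Meldrum's acid (2,2-dimethyl-1,3-dioxane-4,6-dione) | CC1(C)OC(=O)CC(=O)O1 | starting material
5 | 5-(2,4-dihydroxy-3-methoxybenzylidene)-2,2-dimethyl-1,3-dioxane-4,6-dione | COc1c(O)ccc(C=C2C(=O)OC(C)(C)OC2=O)c1O | intermediate
6 | 7-hydroxy-8-methoxy-2-oxo-2H-chromene-3-carboxylic acid | COc1c(O)ccc2cc(C(=O)O)c(=O)oc12 | intermediate
7 | triisopropylsilyl 8-methoxy-2-oxo-7-(triisopropylsilyloxy)-2H-chromene-3-carboxylate | COc1c(O[Si](C(C)C)(C(C)C)C(C)C)ccc2cc(C(=O)O[Si](C(C)C)(C(C)C)C(C)C)c(=O)oc12 | intermediate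
8 | 8-methoxy-2-oxo-7-(triisopropylsilyloxy)-2H-chromene-3-carboxylic acid | COc1c(O[Si](C(C)C)(C(C)C)C(C)C)ccc2cc(C(=O)O)c(=O)oc12 | intermediate
9 | 3-bromo-8-methoxy-7-(triisopropylsilyloxy)-2H-chromen-2-one | COc1c(O[Si](C(C)C)(C(C)C)C(C)C)ccc2cc(Br)c(=O)oc12 | intermediate
10 | 2-methylbut-3-en-2-ol | C=CC(C)(C)O | starting material
11 | 3-[(E)-3-hydroxy-3-methylbut-1-enyl]-8-methoxy-7-(triisopropylsilyloxy)-2H-chromen-2-one | CC(C)(O)/C=C/c1cc2ccc(O[Si](C(C)C)(C(C)C)C(C)C)c(OC)c2oc1=O | intermediate
12 | methanesulfonate of the tertiary alcohol 11 | CC(C)(OS(C)(=O)=O)/C=C/c1cc2ccc(O[Si](C(C)C)(C(C)C)C(C)C)c(OC)c2oc1=O | intermediate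
13 | 3-[(E)-3-methylbuta-1,3-dienyl]-8-methoxy-7-(triisopropylsilyloxy)-2H-chromen-2-one | C=C(C)/C=C/c1cc2ccc(O[Si](C(C)C)(C(C)C)C(C)C)c(OC)c2oc1=O | intermediate
14 | methacrolein (2-methylprop-2-enal) | C=C(C)C=O | starting material
15 | (1S,2R)-1,4-dimethyl-2-[8-methoxy-2-oxo-7-(triisopropylsilyloxy)-2H-chromen-3-yl]cyclohex-3-ene-1-carbaldehyde (formyl and coumarinyl cis) | O=C[C@@]1(C)CCC(C)=C[C@H]1c1cc2ccc(O[Si](C(C)C)(C(C)C)C(C)C)c(OC)c2oc1=O | intermediate
16 | 2-(dichloromethyl)-4,4,5,5-tetramethyl-1,3,2-dioxaborolane | ClC(Cl)B1OC(C)(C)C(C)(C)O1 | starting material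
17 | 2-[bis(dichlorochromio)methyl]-4,4,5,5-tetramethyl-1,3,2-dioxaborolane (gem-dichromium reagent, trivalent chromium) | CC1(C)OB(C([Cr](Cl)Cl)[Cr](Cl)Cl)OC1(C)C | intermediate
18 | pinacol (E)-2-[(1R,2R)-1,4-dimethyl-2-(8-methoxy-2-oxo-7-triisopropylsilyloxy-2H-chromen-3-yl)cyclohex-3-en-1-yl]ethenylboronate | CC1(C)OB(/C=C/[C@@]2(C)CCC(C)=C[C@H]2c2cc3ccc(O[Si](C(C)C)(C(C)C)C(C)C)c(OC)c3oc2=O)OC1(C)C | intermediate
19 | 8-methoxy-3-[(E)-2-[(1R,2R)-2-(8-methoxy-2-oxo-7-triisopropylsilyloxy-2H-chromen-3-yl)-1,4-dimethylcyclohex-3-en-1-yl]ethenyl]-7-(triisopropylsilyloxy)-2H-chromen-2-one | COc1c(O[Si](C(C)C)(C(C)C)C(C)C)ccc2cc(/C=C/[C@@]3(C)CCC(C)=C[C@H]3c3cc4ccc(O[Si](C(C)C)(C(C)C)C(C)C)c(OC)c4oc3=O)c(=O)oc12 | intermediate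
20 | 7-hydroxy-3-[(E)-2-[(1R,2R)-2-(7-hydroxy-8-methoxy-2-oxo-2H-chromen-3-yl)-1,4-dimethylcyclohex-3-en-1-yl]ethenyl]-8-methoxy-2H-chromen-2-one (CNP0264408.1) | COc1c(O)ccc2cc(/C=C/[C@@]3(C)CCC(C)=C[C@H]3c3cc4ccc(O)c(OC)c4oc3=O)c(=O)oc12 | target

**Step count and risks**
Total step count: 10. Longest linear sequence: 10 steps (1 to 20; bromocoumarin 9 is used in steps 5 and 9).

The three steps most likely to fail:

1. Step 7. The cycloaddition may show poor facial or endo selectivity, or may stall because the lactone carbonyl competes with the enal for the boron catalyst or the diene oligomerises under the acid. Fallback: setting out from 13 and 14, the cycloaddition would be run with an achiral Lewis acid (dimethylaluminium chloride Me2AlCl, CH2Cl2, −78 °C) to give the racemic cis aldehyde, that is 15 together with its mirror image, the (1R,2S)-aldehyde F1. The two would be separated by preparative chromatography on a chiral stationary phase, and the route rejoins at 15.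

2. Step 8. Addition of the bulky gem-dichromium reagent to the neopentyl aldehyde, flanked by the quaternary centre and the cis coumarinyl group, may be slow, with reductive side reactions of the aldehyde taking over. Fallback: setting out from 15, Seyferth–Gilbert homologation with the Ohira–Bestmann reagent (dimethyl (1-diazo-2-oxopropyl)phosphonate, K2CO3, MeOH, 0 °C → rt; resilylation if the aryl silyl ether is partly lost) would give the terminal alkyne F2. Syn hydroboration with pinacolborane catalysed by zirconocene chloride hydride Cp2Zr(H)Cl (Et3N, 50 °C) would then deliver the (E)-alkenylboronate, and the route rejoins at 18.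

3. Step 4. Electrophilic bromination of the electron-rich benzo ring (C5 or C6) may compete with ipso attack at C3, or decarboxylation may be incomplete. Fallback: setting out from 6, protodecarboxylation (Cu powder, quinoline, 200 °C) would give 7-hydroxy-8-methoxycoumarin F3, and silylation (TIPSCl, imidazole, DMF) its triisopropylsilyl ether F4. Bromine (CH2Cl2, 0 °C) would add across C3=C4 to give the trans-3,4-dibromo-3,4-dihydrocoumarin F5, and Et3N would eliminate HBr by removal of the acidic C3–H and loss of the benzylic C4 bromide, so that the route rejoins at 9.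

Further compounds
F1 | step 7 | (1R,2S)-1,4-dimethyl-2-[8-methoxy-2-oxo-7-(triisopropylsilyloxy)-2H-chromen-3-yl]cyclohex-3-ene-1-carbaldehyde (enantiomer of 15) | O=C[C@]1(C)CCC(C)=C[C@@H]1c1cc2ccc(O[Si](C(C)C)(C(C)C)C(C)C)c(OC)c2oc1=O
F2 | step 8 | 3-[(1R,6S)-6-ethynyl-3,6-dimethylcyclohex-2-en-1-yl]-8-methoxy-7-(triisopropylsilyloxy)-2H-chromen-2-one (ethynyl in place of the formyl group of 15, same spatial arrangement) | C#C[C@@]1(C)CCC(C)=C[C@H]1c1cc2ccc(O[Si](C(C)C)(C(C)C)C(C)C)c(OC)c2oc1=O
F3 | step 4 | 7-hydroxy-8-methoxy-2H-chromen-2-one | COc1c(O)ccc2ccc(=O)oc12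
F4 | step 4 | 8-methoxy-7-(triisopropylsilyloxy)-2H-chromen-2-one | COc1c(O[Si](C(C)C)(C(C)C)C(C)C)ccc2ccc(=O)oc12
F5 | step 4 | trans-3,4-dibromo-8-methoxy-7-(triisopropylsilyloxy)-3,4-dihydro-2H-chromen-2-one (racemic, one enantiomer drawn) | COc1c(O[Si](C(C)C)(C(C)C)C(C)C)ccc2c1OC(=O)[C@@H](Br)[C@@H]2Br
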